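**Strategy.** With resveratrol-unit numbering (units a, b and c), the target holds two alike five-membered rings: the indane (C7a, C8a, C8b and two carbons of ring D) and the dihydrobenzofuran (O, C7c, C8c and two carbons of ring B). In each, a diarylmethine carbon on a fused arene (C7a; C8c) is bonded to a benzylic CH (C8a; C7c). Both rings are closed at once by twofold 1,5 C–H insertion of diaryl rhodium carbenes generated from an open-chain bis(hydrazone): C7a inserts into C8a–H (aryl groups on C7a and C8a cis, as required), C8c into the 4-methoxybenzyl ether CH2. Friedel–Crafts closure of the eight-membered ring and demethylation follow.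

Key step: step 11

Remarks before the steps:
- Ring letters: ring A = 4-oxygenated phenyl on C7a; ring B = oxygenated ring on C8a (fused in the dihydrobenzofuran); ring C = 4-oxygenated phenyl on C7b; ring D = dioxygenated ring on C8b (fused in the indane); ring E = 4-oxygenated phenyl on C7c; ring F = dioxygenated ring on C8c (part of the eight-membered ring).
- Assumption: 5,7-dimethoxyphthalide (1) is taken as purchasable.
- Assumption: the catalyst enantiomer that sets C8c as R in the ether insertion is written Rh2(R-PTAD)4, dirhodium tetrakis[(R)-(1-adamantyl)(phthalimido)acetate]; if the sense is opposite, the S catalyst takes its place.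

**Route**

Step 1
Reactants: 1 5,7-dimethoxyphthalide
Product: 2 7-hydroxy-5-methoxyphthalide
Conditions: BCl3, CH2Cl2, −78 °C → 0 °C; aq. work-up
Reagents that add atoms: none
Why: Chelation of boron between the lactone carbonyl and the peri (position 7) methoxy oxygen should direct Lewis-acid ether cleavage to that group only.

Step 2
Reactants: 2 7-hydroxy-5-methoxyphthalide; 3 4-methoxybenzyl chloride
Product: 4 5-methoxy-7-[(4-methoxybenzyl)oxy]phthalide
Conditions: K2CO3, NaI (cat.), DMF, 60 °C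
Reagents that add atoms: none
Why: Williamson ether synthesis; the benzyl CH2 installed here later becomes C7c and its aryl group ring E.

Step 3
Reactants: 4 5-methoxy-7-[(4-methoxybenzyl)oxy]phthalide; 5 1-bromo-3,5-dimethoxybenzene
Product: 7 (3,5-dimethoxyphenyl){2-(hydroxymethyl)-4-methoxy-6-[(4-methoxybenzyl)oxy]phenyl}methanone, via 3,5-dimethoxyphenyllithium 6 (not isolated)
Conditions: 5, n-BuLi, THF, −78 °C; then 4, −78 °C; H2O quench
Reagents that add atoms: none
Why: Bromine–lithium exchange and single addition of the aryllithium to the lactone; the lithium lactolate persists at −78 °C, which should prevent a second addition, and opens to the hydroxy ketone on work-up.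

Step 4
Reactants: 7 (3,5-dimethoxyphenyl){2-(hydroxymethyl)-4-methoxy-6-[(4-methoxybenzyl)oxy]phenyl}methanone
Product: 8 {2-(bromomethyl)-4-methoxy-6-[(4-methoxybenzyl)oxy]phenyl}(3,5-dimethoxyphenyl)methanone
Conditions: CBr4, PPh3, CH2Cl2, 0 °C; used directly
Reagents that add atoms: carbon tetrabromide, BrC(Br)(Br)Br
Why: Appel reaction of the primary benzylic alcohol (open hydroxy-ketone form) under neutral conditions that leave ketone and ethers intact.

Step 5
Reactants: 9 methyl 2-(3,5-dimethoxyphenyl)acetate; 10 4-methoxybenzoyl chloride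
Product: 11 methyl 2-[3,5-dimethoxy-2-(4-methoxybenzoyl)phenyl]acetate
Conditions: SnCl4, CH2Cl2, 0 °C → rt
Reagents that add atoms: none
Why: Friedel–Crafts acylation at ring position 2 (para to one methoxy, ortho to the other), the site known to react in 3,5-dimethoxyphenylacetates; SnCl4 should spare the ortho methoxy group.

Step 6
Reactants: 11 methyl 2-[3,5-dimethoxy-2-(4-methoxybenzoyl)phenyl]acetate
Product: 12 2-[3,5-dimethoxy-2-(4-methoxybenzoyl)phenyl]acetic acid
Conditions: LiOH, THF/H2O, rt; then HCl to pH 3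
Reagents that add atoms: lithium hydroxide, [Li+].[OH-]
Why: Saponification of the methyl ester.

Step 7
Reactants: 12 2-[3,5-dimethoxy-2-(4-methoxybenzoyl)phenyl]acetic acid; 13 (S)-4-benzyl-5,5-dimethyloxazolidin-2-one
Product: 15 (S)-4-benzyl-3-{2-[3,5-dimethoxy-2-(4-methoxybenzoyl)phenyl]acetyl}-5,5-dimethyloxazolidin-2-one, via mixed pivalic anhydride 14 (not isolated)
Conditions: pivaloyl chloride, Et3N, THF, −20 °C; then 13, LiCl, −20 °C → rt
Reagents that add atoms: none
Why: N-Acylation of the oxazolidinone auxiliary by the mixed anhydride under LiCl/Et3N activation.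

Step 8
Reactants: 15 (S)-4-benzyl-3-{2-[3,5-dimethoxy-2-(4-methoxybenzoyl)phenyl]acetyl}-5,5-dimethyloxazolidin-2-one; 8 {2-(bromomethyl)-4-methoxy-6-[(4-methoxybenzyl)oxy]phenyl}(3,5-dimethoxyphenyl)methanone
Product: 17 (S)-4-benzyl-3-{(2S)-2-[3,5-dimethoxy-2-(4-methoxybenzoyl)phenyl]-3-[2-(3,5-dimethoxybenzoyl)-5-methoxy-3-(4-methoxybenzyloxy)phenyl]propanoyl}-5,5-dimethyloxazolidin-2-one, via sodium enolate 16 (not isolated)
Conditions: NaN(SiMe3)2, THF, −78 °C; then 8, −78 → −30 °C
Reagents that add atoms: none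
Why: Oxazolidinone-auxiliary asymmetric enolate alkylation: the chelated Z-enolate is shielded on one face by the auxiliary benzyl group, so the benzylic bromide should enter from the other face and set C8b as S.

Step 9
Reactants: 17 the alkylated imide (full name in step 8)
Product: 18 (2S)-2-[3,5-dimethoxy-2-(4-methoxybenzoyl)phenyl]-3-[2-(3,5-dimethoxybenzoyl)-5-methoxy-3-(4-methoxybenzyloxy)phenyl]-1-(morpholin-4-yl)propan-1-one
Conditions: morpholine, AlMe3, CH2Cl2, 0 °C → 35 °C; aq. KNaC4H4O6 (potassium sodium tartrate) work-up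
Reagents that add atoms: morpholine, C1COCCN1
Why: Aluminium-amide aminolysis of the imide; the gem-dimethyl group blocks attack at the ring carbonyl so the exocyclic acyl group is transferred without touching C8b, and the tertiary amide (no hydrogen on C7b, slow to react with hydrazine) is the later ketone precursor.

Step 10
Reactants: 18 the diketo morpholine amide (full name in step 9)
Product: 19 bis(hydrazone) of 18 (both diaryl ketones as C=N–NH2, E/Z undefined)
Conditions: N2H4·H2O (excess), AcOH (cat.), EtOH, 90 °C, sealed tube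
Reagents that add atoms: hydrazine (as the monohydrate), NN
Why: Condensation of both diaryl ketones with hydrazine; forcing conditions are chosen because each carbonyl has two ortho substituents, and the tertiary amide and the ethers should be inert.

Step 11
Reactants: 19 bis(hydrazone) of 18
Product: 21 {(1S,2R,3R)-2-[(2S,3R)-3-(3,5-dimethoxyphenyl)-6-methoxy-2-(4-methoxyphenyl)-2,3-dihydrobenzofuran-4-yl]-4,6-dimethoxy-3-(4-methoxyphenyl)-2,3-dihydro-1H-inden-1-yl}(morpholin-4-yl)methanone (indane 1,2-trans and 2,3-cis; dihydrobenzofuran cis), via bis(diazo) compound 20 (not isolated)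
Conditions: MnO2, CH2Cl2, rt, dark; filter; Rh2(R-PTAD)4 (2 mol%), CH2Cl2, −20 °C → rt
Reagents that add atoms: none
Why: MnO2 dehydrogenates both hydrazones to diaryldiazomethanes, and the divalent-rhodium carboxylate expels N2 from each to give two diaryl (donor/donor) rhodium carbenes that insert into the C–H bond in 1,5-relation. The closest known reaction type is the enantioselective intramolecular C–H insertion of donor/donor carbenes that turns 2-(benzyloxy)benzophenone hydrazones into cis-2,3-diaryl-2,3-dihydrobenzofurans and 2-alkylbenzophenone hydrazones into 1,2-disubstituted indanes. The C8c carbene inserts into the ether CH2 (forms C8c–C7c, closes the dihydrofuran ring by 1,5-insertion), and the C7a carbene inserts into the benzylic C8a–H (forms C7a–C8a, closes the indane ring by 1,5-insertion). C8c (R), with C7c cis to it, should be set by the chiral catalyst as on the parent substrates; C8a should be set by the existing C8b centre, because the aryl group on C8a avoids the amide on C8b in the envelope-like transition state, and C7a by the inherent cis preference of the concerted insertion, which places ring A syn to ring B. Site selectivity is built into the substrate: the C8c carbene finds an ether CH2 that is both alpha to oxygen and benzylic while the competing C8b–H is alpha to a carbonyl and deactivated, and the C7a carbene finds only the C8a hydrogens because C7b is a carbonyl carbon without hydrogen; diaryl carbenes have no beta hydrogen to shift. C7c emerges with the cis (wrong) configuration and is corrected in step 12.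

Step 12
Reactants: 21 the cis-dihydrobenzofuran indane amide (full name in step 11)
Product: 22 {(1S,2R,3R)-2-[(2R,3R)-3-(3,5-dimethoxyphenyl)-6-methoxy-2-(4-methoxyphenyl)-2,3-dihydrobenzofuran-4-yl]-4,6-dimethoxy-3-(4-methoxyphenyl)-2,3-dihydro-1H-inden-1-yl}(morpholin-4-yl)methanone (dihydrobenzofuran trans)
Conditions: CF3CO2H, CH2Cl2, 0 °C → rt
Reagents that add atoms: none
Why: Acid-mediated epimerisation: reversible ionisation of the benzylic C7c–O bond (4-methoxybenzyl cation) and reclosure under thermodynamic control should give the trans-2,3-diaryl dihydrobenzofuran with C8c untouched.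

Step 13
Reactants: 22 the trans-dihydrobenzofuran indane amide (full name in step 12); 23 4-methoxyphenylmagnesium bromide
Product: 24 {(1S,2R,3R)-2-[(2R,3R)-3-(3,5-dimethoxyphenyl)-6-methoxy-2-(4-methoxyphenyl)-2,3-dihydrobenzofuran-4-yl]-4,6-dimethoxy-3-(4-methoxyphenyl)-2,3-dihydro-1H-inden-1-yl}(4-methoxyphenyl)methanone
Conditions: 23 (3 equiv), THF, 0 °C → rt; aq. work-up
Reagents that add atoms: none
Why: Acyl substitution of the morpholine amide by the aryl Grignard reagent through a stable tetrahedral magnesium adduct (no over-addition); C8b, now alpha to the ketone, already has the thermodynamically preferred trans relation to the aryl group on C8a.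

Step 14
Reactants: 24 the aryl ketone (full name in step 13)
Product: 25 {(1S,2R,3R)-2-[(2R,3R)-3-(3,5-dimethoxyphenyl)-6-methoxy-2-(4-methoxyphenyl)-2,3-dihydrobenzofuran-4-yl]-4,6-dimethoxy-3-(4-methoxyphenyl)-2,3-dihydro-1H-inden-1-yl}(4-methoxyphenyl)methanol (both C7b epimers)
Conditions: NaBH4, MeOH/THF, 0 °C → rt
Reagents that add atoms: none
Why: Hydride reduction of the ketone; the C7b configuration is irrelevant because this centre is ionised in the next step.

Step 15
Reactants: 25 the carbinol (full name in step 14)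
Product: 26 octa-O-methyl ether of the target
Conditions: CF3SO3H (10 mol%), (CF3)2CHOH, 0 °C, high dilution
Reagents that add atoms: none
Why: Dehydrative intramolecular Friedel–Crafts alkylation: the 4-methoxybenzylic cation at C7b is attacked by the ortho carbon of ring F (para to a methoxy group) to close the eight-membered ring; C7b should be set by approach from the only cation face the tether reaches with ring C turned outward, and the trans relation of C8a and C8b excludes the five-membered closure onto ring B.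

Step 16
Reactants: 26 octa-O-methyl ether of the target
Product: 27 target
Conditions: BBr3 (excess), CH2Cl2, −78 °C → rt; MeOH, then H2O
Reagents that add atoms: none
Why: Lewis-acid cleavage of the eight aryl methyl ethers; no alkene or carbinol remains that could react with the acid.

**Compound list**

1 | 5,7-dimethoxyphthalide | O=C1OCc2cc(OC)cc(OC)c12 | starting material
2 | 7-hydroxy-5-methoxyphthalide | O=C1OCc2cc(OC)cc(O)c12 | intermediate
3 | 4-methoxybenzyl chloride | COc1ccc(CCl)cc1 | starting material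
4 | 5-methoxy-7-[(4-methoxybenzyl)oxy]phthalide | O=C1OCc2cc(OC)cc(OCc3ccc(OC)cc3)c12 | intermediate
5 | 1-bromo-3,5-dimethoxybenzene | COc1cc(Br)cc(OC)c1 | starting material
6 | 3,5-dimethoxyphenyllithium | [Li]c1cc(OC)cc(OC)c1 | intermediate
7 | (3,5-dimethoxyphenyl){2-(hydroxymethyl)-4-methoxy-6-[(4-methoxybenzyl)oxy]phenyl}methanone | OCc1cc(OC)cc(OCc2ccc(OC)cc2)c1C(=O)c1cc(OC)cc(OC)c1 | intermediate
8 | {2-(bromomethyl)-4-methoxy-6-[(4-methoxybenzyl)oxy]phenyl}(3,5-dimethoxyphenyl)methanone | BrCc1cc(OC)cc(OCc2ccc(OC)cc2)c1C(=O)c1cc(OC)cc(OC)c1 | intermediate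
9 | methyl 2-(3,5-dimethoxyphenyl)acetate | COC(=O)Cc1cc(OC)cc(OC)c1 | starting material
10 | 4-methoxybenzoyl chloride | COc1ccc(C(Cl)=O)cc1 | starting material
11 | methyl 2-[3,5-dimethoxy-2-(4-methoxybenzoyl)phenyl]acetate | COC(=O)Cc1cc(OC)cc(OC)c1C(=O)c1ccc(OC)cc1 | intermediate
12 | 2-[3,5-dimethoxy-2-(4-methoxybenzoyl)phenyl]acetic acid | OC(=O)Cc1cc(OC)cc(OC)c1C(=O)c1ccc(OC)cc1 | intermediate
13 | (S)-4-benzyl-5,5-dimethyloxazolidin-2-one | O=C1N[C@@H](Cc2ccccc2)C(C)(C)O1 | starting material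
14 | mixed anhydride of 12 with pivalic acid | CC(C)(C)C(=O)OC(=O)Cc1cc(OC)cc(OC)c1C(=O)c1ccc(OC)cc1 | intermediate
15 | (S)-4-benzyl-3-{2-[3,5-dimethoxy-2-(4-methoxybenzoyl)phenyl]acetyl}-5,5-dimethyloxazolidin-2-one | O=C(Cc1cc(OC)cc(OC)c1C(=O)c1ccc(OC)cc1)N1C(=O)OC(C)(C)[C@@H]1Cc1ccccc1 | intermediate
16 | sodium enolate of 15 | [Na+].[O-]C(=Cc1cc(OC)cc(OC)c1C(=O)c1ccc(OC)cc1)N1C(=O)OC(C)(C)[C@@H]1Cc1ccccc1 | intermediate
17 | (S)-4-benzyl-3-{(2S)-2-[3,5-dimethoxy-2-(4-methoxybenzoyl)phenyl]-3-[2-(3,5-dimethoxybenzoyl)-5-methoxy-3-(4-methoxybenzyloxy)phenyl]propanoyl}-5,5-dimethyloxazolidin-2-one | O=C([C@@H](Cc1cc(OC)cc(OCc2ccc(OC)cc2)c1C(=O)c1cc(OC)cc(OC)c1)c1cc(OC)cc(OC)c1C(=O)c1ccc(OC)cc1)N1C(=O)OC(C)(C)[C@@H]1Cc1ccccc1 | intermediate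
18 | (2S)-2-[3,5-dimethoxy-2-(4-methoxybenzoyl)phenyl]-3-[2-(3,5-dimethoxybenzoyl)-5-methoxy-3-(4-methoxybenzyloxy)phenyl]-1-(morpholin-4-yl)propan-1-one | O=C([C@@H](Cc1cc(OC)cc(OCc2ccc(OC)cc2)c1C(=O)c1cc(OC)cc(OC)c1)c1cc(OC)cc(OC)c1C(=O)c1ccc(OC)cc1)N1CCOCC1 | intermediate
19 | bis(hydrazone) of 18 | O=C([C@@H](Cc1cc(OC)cc(OCc2ccc(OC)cc2)c1C(=NN)c1cc(OC)cc(OC)c1)c1cc(OC)cc(OC)c1C(=NN)c1ccc(OC)cc1)N1CCOCC1 | intermediate
20 | bis(diaryldiazomethane) from 19 | O=C([C@@H](Cc1cc(OC)cc(OCc2ccc(OC)cc2)c1C(=[N+]=[N-])c1cc(OC)cc(OC)c1)c1cc(OC)cc(OC)c1C(=[N+]=[N-])c1ccc(OC)cc1)N1CCOCC1 | intermediate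
21 | {(1S,2R,3R)-2-[(2S,3R)-3-(3,5-dimethoxyphenyl)-6-methoxy-2-(4-methoxyphenyl)-2,3-dihydrobenzofuran-4-yl]-4,6-dimethoxy-3-(4-methoxyphenyl)-2,3-dihydro-1H-inden-1-yl}(morpholin-4-yl)methanone (cis-dihydrobenzofuran) | O=C(N1CCOCC1)[C@@H]1c2cc(OC)cc(OC)c2[C@@H](c2ccc(OC)cc2)[C@H]1c1cc(OC)cc2c1[C@@H](c1cc(OC)cc(OC)c1)[C@@H](c1ccc(OC)cc1)O2 | intermediate
22 | {(1S,2R,3R)-2-[(2R,3R)-3-(3,5-dimethoxyphenyl)-6-methoxy-2-(4-methoxyphenyl)-2,3-dihydrobenzofuran-4-yl]-4,6-dimethoxy-3-(4-methoxyphenyl)-2,3-dihydro-1H-inden-1-yl}(morpholin-4-yl)methanone (trans-dihydrobenzofuran) | O=C(N1CCOCC1)[C@@H]1c2cc(OC)cc(OC)c2[C@@H](c2ccc(OC)cc2)[C@H]1c1cc(OC)cc2c1[C@@H](c1cc(OC)cc(OC)c1)[C@H](c1ccc(OC)cc1)O2 | intermediate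
23 | 4-methoxyphenylmagnesium bromide | COc1ccc([Mg]Br)cc1 | starting material
24 | {(1S,2R,3R)-2-[(2R,3R)-3-(3,5-dimethoxyphenyl)-6-methoxy-2-(4-methoxyphenyl)-2,3-dihydrobenzofuran-4-yl]-4,6-dimethoxy-3-(4-methoxyphenyl)-2,3-dihydro-1H-inden-1-yl}(4-methoxyphenyl)methanone | O=C(c1ccc(OC)cc1)[C@@H]1c2cc(OC)cc(OC)c2[C@@H](c2ccc(OC)cc2)[C@H]1c1cc(OC)cc2c1[C@@H](c1cc(OC)cc(OC)c1)[C@H](c1ccc(OC)cc1)O2 | intermediate
25 | carbinol from 24, {(1S,2R,3R)-indan-1-yl}(4-methoxyphenyl)methanol with the substituents of 24, both C7b epimers | OC(c1ccc(OC)cc1)[C@@H]1c2cc(OC)cc(OC)c2[C@@H](c2ccc(OC)cc2)[C@H]1c1cc(OC)cc2c1[C@@H](c1cc(OC)cc(OC)c1)[C@H](c1ccc(OC)cc1)O2 | intermediate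
26 | octa-O-methyl ether of the target | COc1ccc([C@@H]2c3c(OC)cc(OC)cc3[C@H]3[C@H](c4ccc(OC)cc4)c4c(OC)cc(OC)cc4[C@@H]4c5c(cc(OC)cc5[C@H]23)O[C@H]4c2ccc(OC)cc2)cc1 | intermediate
27 | target | Oc1ccc([C@@H]2c3c(O)cc(O)cc3[C@H]3[C@H](c4ccc(O)cc4)c4c(O)cc(O)cc4[C@@H]4c5c(cc(O)cc5[C@H]23)O[C@H]4c2ccc(O)cc2)cc1 | target

**Totals.** Total step count: 16. Longest linear sequence: 13 steps (steps 1–4, then 8–16).

**Steps most likely to fail**

Step 11 (key step). The two carbene centres may interfere with each other. The catalyst enantiomer chosen for the ether insertion may work against the substrate control of the indane insertion and erode its diastereoselectivity, or the C7a carbene may be intercepted by the neighbouring amide oxygen before it reaches C8a–H. The fallback separates the two insertions; it sets out from 7 and comes back at 22. Silylation of 7 (tert-butyldimethylsilyl chloride, imidazole) would give the silyl ether F1, and condensation with N2H4·H2O the hydrazone F2. MnO2 would give the diazo compound F3, which with Rh2(R-PTAD)4 should undergo the single, catalyst-controlled ether insertion to the cis-dihydrobenzofuran silyl ether F4. CF3CO2H in wet CH2Cl2 would epimerise C7c and remove the silyl group to give the trans alcohol F5, and CBr4/PPh3 the bromide F6. Alkylation of enolate 16 with F6 would give the imide F7, and AlMe3/morpholine the amide F8. N2H4·H2O would give the mono-hydrazone F9 and MnO2 the diazo compound F10. One insertion into C8a–H under Rh2(OAc)4, now steered only by C8b, would then close the indane and give 22.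

Step 15. The benzylic cation at C7b may lose the C8b proton faster than the eight-membered ring closes; reprotonation from the other face would then allow irreversible five-membered closure onto the free ortho position of ring B. The fallback avoids a free cation next to C8b–H until the ring is closed; it sets out from 22 and comes back at 26. Cp2Zr(H)Cl would reduce the amide to the aldehyde F11. SnCl4 at −78 °C should effect intramolecular hydroxyalkylation of ring F to the cyclic benzylic alcohol F12. Dess–Martin periodinane would give the cyclic ketone F13, and 23 with CeCl3 the tertiary alcohol F14. Ionic hydrogenation (Et3SiH, CF3CO2H) would then give 26.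

Step 10. Condensation may stall at the two doubly ortho-substituted carbonyl groups. The free NH2 of the C7a hydrazone may also attack the neighbouring morpholine amide and close a seven-membered cyclic acyl hydrazide, and prolonged heating with hydrazine may begin to erode the C8b centre. The fallback replaces direct condensation by catalysed silyl-hydrazone exchange; it sets out from 18 and comes back at 19. 1,2-Bis(tert-butyldimethylsilyl)hydrazine with catalytic Sc(OTf)3 should give the bis(N-silylhydrazone) F15 under mild conditions, with nitrogen kept non-nucleophilic. n-Bu4NF in MeOH at 0 °C would then release 19 for immediate oxidation.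

Further compounds
F1 | step 11 | tert-butyldimethylsilyl ether of 7 | CC(C)(C)[Si](C)(C)OCc1cc(OC)cc(OCc2ccc(OC)cc2)c1C(=O)c1cc(OC)cc(OC)c1
F2 | step 11 | hydrazone of the silyl ether of 7 | CC(C)(C)[Si](C)(C)OCc1cc(OC)cc(OCc2ccc(OC)cc2)c1C(=NN)c1cc(OC)cc(OC)c1
F3 | step 11 | diaryldiazomethane from the hydrazone of the silyl ether of 7 | CC(C)(C)[Si](C)(C)OCc1cc(OC)cc(OCc2ccc(OC)cc2)c1C(=[N+]=[N-])c1cc(OC)cc(OC)c1
F4 | step 11 | tert-butyl{[(2S,3R)-3-(3,5-dimethoxyphenyl)-6-methoxy-2-(4-methoxyphenyl)-2,3-dihydrobenzofuran-4-yl]methoxy}dimethylsilane (cis) | CC(C)(C)[Si](C)(C)OCc1cc(OC)cc2c1[C@@H](c1cc(OC)cc(OC)c1)[C@@H](c1ccc(OC)cc1)O2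
F5 | step 11 | [(2R,3R)-3-(3,5-dimethoxyphenyl)-6-methoxy-2-(4-methoxyphenyl)-2,3-dihydrobenzofuran-4-yl]methanol (trans) | OCc1cc(OC)cc2c1[C@@H](c1cc(OC)cc(OC)c1)[C@H](c1ccc(OC)cc1)O2
F6 | step 11 | (2R,3R)-4-(bromomethyl)-3-(3,5-dimethoxyphenyl)-6-methoxy-2-(4-methoxyphenyl)-2,3-dihydrobenzofuran | BrCc1cc(OC)cc2c1[C@@H](c1cc(OC)cc(OC)c1)[C@H](c1ccc(OC)cc1)O2
F7 | step 11 | (S)-4-benzyl-3-{(2S)-2-[3,5-dimethoxy-2-(4-methoxybenzoyl)phenyl]-3-[(2R,3R)-3-(3,5-dimethoxyphenyl)-6-methoxy-2-(4-methoxyphenyl)-2,3-dihydrobenzofuran-4-yl]propanoyl}-5,5-dimethyloxazolidin-2-one | O=C([C@@H](Cc1cc(OC)cc2c1[C@@H](c1cc(OC)cc(OC)c1)[C@H](c1ccc(OC)cc1)O2)c1cc(OC)cc(OC)c1C(=O)c1ccc(OC)cc1)N1C(=O)OC(C)(C)[C@@H]1Cc1ccccc1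
F8 | step 11 | morpholine amide from the dihydrobenzofuran imide | O=C([C@@H](Cc1cc(OC)cc2c1[C@@H](c1cc(OC)cc(OC)c1)[C@H](c1ccc(OC)cc1)O2)c1cc(OC)cc(OC)c1C(=O)c1ccc(OC)cc1)N1CCOCC1
F9 | step 11 | hydrazone of the dihydrobenzofuran keto morpholine amide | O=C([C@@H](Cc1cc(OC)cc2c1[C@@H](c1cc(OC)cc(OC)c1)[C@H](c1ccc(OC)cc1)O2)c1cc(OC)cc(OC)c1C(=NN)c1ccc(OC)cc1)N1CCOCC1
F10 | step 11 | diaryldiazomethane from the dihydrobenzofuran hydrazone | O=C([C@@H](Cc1cc(OC)cc2c1[C@@H](c1cc(OC)cc(OC)c1)[C@H](c1ccc(OC)cc1)O2)c1cc(OC)cc(OC)c1C(=[N+]=[N-])c1ccc(OC)cc1)N1CCOCC1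
F11 | step 15 | (1S,2R,3R)-indane-1-carbaldehyde corresponding to 22 | O=C[C@@H]1c2cc(OC)cc(OC)c2[C@@H](c2ccc(OC)cc2)[C@H]1c1cc(OC)cc2c1[C@@H](c1cc(OC)cc(OC)c1)[C@H](c1ccc(OC)cc1)O2
F12 | step 15 | eight-membered-ring benzylic alcohol (hydroxyl on C7b, ring C absent, C7b epimers) | COc1ccc([C@@H]2c3c(OC)cc(OC)cc3[C@H]3C(O)c4c(OC)cc(OC)cc4[C@@H]4c5c(cc(OC)cc5[C@H]23)O[C@H]4c2ccc(OC)cc2)cc1
F13 | step 15 | eight-membered-ring ketone (carbonyl at C7b) | COc1ccc([C@@H]2c3c(OC)cc(OC)cc3[C@H]3C(=O)c4c(OC)cc(OC)cc4[C@@H]4c5c(cc(OC)cc5[C@H]23)O[C@H]4c2ccc(OC)cc2)cc1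
F14 | step 15 | tertiary alcohol with hydroxyl and ring C on C7b (C7b epimers) | COc1ccc([C@@H]2c3c(OC)cc(OC)cc3[C@H]3C(O)(c4ccc(OC)cc4)c4c(OC)cc(OC)cc4[C@@H]4c5c(cc(OC)cc5[C@H]23)O[C@H]4c2ccc(OC)cc2)cc1
F15 | step 10 | bis(N-tert-butyldimethylsilyl hydrazone) of 18 | O=C([C@@H](Cc1cc(OC)cc(OCc2ccc(OC)cc2)c1C(=NN[Si](C)(C)C(C)(C)C)c1cc(OC)cc(OC)c1)c1cc(OC)cc(OC)c1C(=NN[Si](C)(C)C(C)(C)C)c1ccc(OC)cc1)N1CCOCC1
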